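## Retrosynthetic overview

1. The acetate and myristate go on last; before that, the C8–C9 bond joins a ring half (lactone-derived carboxylate) and a tail half ((E)-alkenyl iodide) in a light-driven iron/nickel decarboxylative alkenylation.
2. The (Z)-tetrasubstituted enal comes from 1,4-hydrogenation of a 2-substituted 1,3-diene, made from the enol triflate of a ring ketone.
3. The C5 carbinol and C6 quaternary centre come from MeMgBr addition and a Michael addition on a 2-methyl-3-alkylcyclohexanone, itself from cyclobutane cleavage of a 4-substituted nopinone.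
4. Rings: the only carbocycle is the six-membered ring carried in from nopinone (cyclobutane opened in step 3); a temporary δ-lactone closes in step 5 and is opened in step 16.
5. The tail comes from two carboaluminations and opening of serine-derived methyl (R)-glycidate, which supplies C11.

Assumption: (1S,5R)-(−)-nopinone is bought; it is otherwise one ozonolysis from (+)-β-pinene.
Locants (target numbering): ring C1 = CH bearing the O(CH2)3 chain, C2 = enal-bearing carbon, C3/C4 = CH2, C5 = carbinol carbon, C6 = quaternary carbon; side chain C7–C18 counted outward from C6 (C11 = oxygenated carbon).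

## Route

**Step 1**
Reactants: 1 (1S,5R)-6,6-dimethylbicyclo[3.1.1]heptan-2-one, (−)-nopinone
Product: 3 (1S,5S)-6,6-dimethylbicyclo[3.1.1]hept-3-en-2-one (apoverbenone), via lithium enolate 2 (not isolated)
Conditions: LiN(i-Pr)2, THF, −78 °C; then PhS(Cl)=N-t-Bu, −78 °C
Reagents that add atoms: none
Why: Mukaiyama one-pot ketone dehydrogenation (enolate sulfenylation then syn-elimination) at the only enolisable side; no stereocentre is touched (the C5 label changes by CIP priorities only).

**Step 2**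
Reactants: 3 apoverbenone
Product: 5 (1S,4R,5S)-4-[3-(tert-butyldiphenylsilyloxy)propyl]-3,6,6-trimethylbicyclo[3.1.1]heptan-2-one (C3 epimer mixture, C4 chain anti to the CMe2 bridge), via bromomagnesium enolate 4 (not isolated)
Conditions: t-BuPh2SiO(CH2)3MgBr (from the bromide and Mg), CuBr·SMe2 (10 mol %), THF, −78 → −40 °C; then MeI, DMPU, −40 → 0 °C
Reagents that add atoms: [3-(tert-butyldiphenylsilyloxy)propyl]magnesium bromide, Br[Mg]CCCO[Si](c1ccccc1)(c1ccccc1)C(C)(C)C; iodomethane, CI
Why: copper-catalysed conjugate addition on the face anti to the gem-dimethyl bridge sets the future ring C1 from the pinane chirality, and the enolate is then C-methylated (tandem 1,4-addition/alkylation; the methyl epimers converge in step 4).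

**Step 3**
Reactants: 5 bicyclic ketone
Product: 7 (3R,4S)-3-[3-(tert-butyldiphenylsilyloxy)propyl]-2-methyl-4-(prop-1-en-2-yl)cyclohexan-1-one (C2 epimer mixture; C3 and C4 substituents trans), via iodo silyl enol ether 6 (not isolated)
Conditions: Me3SiCl, NaI, MeCN, −20 °C; DBU, 25 °C; then 1 M HCl, THF, 0 °C
Reagents that add atoms: none
Why: iodotrimethylsilane cleaves the cyclobutane bond α to the carbonyl (known pinane-to-menthane opening giving enol silane plus tertiary iodide), E2 elimination gives the isopropenyl group and the enol ether is hydrolysed; the chain-bearing stereocentre is untouched, and any isopropylidene isomer converges in step 6.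

**Step 4**
Reactants: 7 monocyclic ketone
Product: 8 methyl 3-[(1S,2R,3S)-2-[3-(tert-butyldiphenylsilyloxy)propyl]-1-methyl-6-oxo-3-(prop-1-en-2-yl)cyclohexyl]propanoate
Conditions: methyl acrylate (1.2 equiv), t-BuOK (0.2 equiv), t-BuOH/THF, 0 → 25 °C
Reagents that add atoms: methyl acrylate, C=CC(=O)OC
Why: Michael addition of the thermodynamic (more substituted) enolate; the acrylate approaches C6 anti to the adjacent C1 chain, so the new quaternary centre has its propanoate arm trans to the C1 chain and the methyl cis to it.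

**Step 5**
Reactants: 8 keto ester
Product: 10 (4aS,5R,6S,8aS)-5-[3-(tert-butyldiphenylsilyloxy)propyl]-4a,8a-dimethyl-6-(prop-1-en-2-yl)octahydro-2H-chromen-2-one (trans-fused δ-lactone), via hydroxy ester 9 (not isolated)
Conditions: MeMgBr, CeCl3, THF, −78 → 25 °C
Reagents that add atoms: methylmagnesium bromide, C[Mg]Br
Why: chemoselective organocerium 1,2-addition to the ketone from the face anti to the axial C6 methyl (axial attack) sets C5 with OH cis to the C6 methyl, and the tertiary alkoxide lactonises onto the methyl ester.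

**Step 6**
Reactants: 10 lactone
Product: 13 ketolactone (10 in which the isopropenyl-bearing ring carbon C2 has become C=O), via methoxy hydroperoxide 11 (not isolated), via TEMPO alkoxyamine 12 (not isolated)
Conditions: O3, MeOH/CH2Cl2, −78 °C; FeSO4·7H2O, TEMPO, −78 → 25 °C; then mCPBA, 25 °C
Reagents that add atoms: TEMPO, CC1(C)CCCC(C)(C)N1[O]
Why: oxodealkenylation (ozonolysis, iron-mediated alkoxy-radical β-scission, TEMPO capture, oxidative N–O elimination) replaces the isopropenyl group by a carbonyl; C1, now α to the ketone, sits in its strongly favoured equatorial configuration.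

**Step 7**
Reactants: 13 ketolactone
Product: 15 enol triflate of 13 (C2–OTf, C2=C3), via potassium enolate 14 (not isolated)
Conditions: KN(SiMe3)2, THF, −78 °C; PhNTf2, −78 → 0 °C
Reagents that add atoms: N-phenylbis(trifluoromethanesulfonimide), O=S(=O)(N(c1ccccc1)S(=O)(=O)C(F)(F)F)C(F)(F)F
Why: kinetic deprotonation at the unhindered C3 methylene (not at the tertiary C1) followed by O-triflation gives the regiodefined enol triflate.

**Step 8**
Reactants: 15 enol triflate
Product: 16 diene acetal (15 with OTf replaced by a 3,3-diethoxyprop-1-en-2-yl group)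
Conditions: 2-bromo-3,3-diethoxyprop-1-ene, t-BuLi, Et2O, −78 °C; ZnBr2; then 15, Pd(PPh3)4 (5 mol %), THF, 25 → 45 °C
Reagents that add atoms: 2-bromo-3,3-diethoxyprop-1-ene, C=C(Br)C(OCC)OCC
Why: Negishi cross-coupling of the enol triflate with the α-metallated acrolein acetal builds the 2,3-disubstituted 1,3-diene.

**Step 9**
Reactants: 16 diene acetal
Product: 17 (Z)-alkene acetal (ring C2=C(CH3)CH(OEt)2, acetal carbon cis to C1, methyl cis to C3)
Conditions: (η6-naphthalene)Cr(CO)3 (20 mol %), H2 (70 atm), acetone, 25 °C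
Reagents that add atoms: none
Why: chromium tricarbonyl-catalysed 1,4-hydrogenation of the s-cis η4-diene delivers hydrogen to the two termini (C3 and the exo-methylene), so the new methyl must lie cis to C3 and the Z tetrasubstituted alkene is fixed by the diene geometry.

**Step 10**
Reactants: 18 6-methylhept-5-en-2-one
Product: 20 6-methylhept-5-en-1-yne, via enol phosphate 19 (not isolated)
Conditions: LiN(i-Pr)2, THF, −78 °C; ClP(O)(OEt)2; then LiN(i-Pr)2 (2.3 equiv), −78 → 25 °C
Reagents that add atoms: none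
Why: Negishi methyl ketone to terminal alkyne conversion (kinetic enol phosphate, then elimination).

**Step 11**
Reactants: 20 alkyne
Product: 22 (E)-1-iodo-2,6-dimethylhepta-1,5-diene, via alkenylalane 21 (not isolated)
Conditions: Me3Al, Cp2ZrCl2 (20 mol %), CH2Cl2, 0 → 25 °C; then I2, THF, −30 °C
Reagents that add atoms: trimethylaluminium, C[Al](C)C; iodine, II
Why: zirconium-catalysed syn-carboalumination (Negishi) and iodinolysis with retention give the E trisubstituted alkenyl iodide.

**Step 12**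
Reactants: 22 alkenyl iodide; 23 methyl (2R)-oxirane-2-carboxylate (methyl (R)-glycidate, from L-serine)
Product: 25 methyl (2R,4E)-2-hydroxy-5,9-dimethyldeca-4,8-dienoate, via alkenylmagnesium bromide 24 (not isolated)
Conditions: 22, t-BuLi (2 equiv), Et2O, −78 °C; MgBr2·OEt2; then CuBr·SMe2 (10 mol %), 23, THF, −50 → −30 °C
Reagents that add atoms: none
Why: copper-catalysed SN2 opening of the glycidate at its CH2 terminus by the alkenyl Grignard keeps the alkene geometry and leaves the bought stereocentre (future C11) untouched.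

**Step 13**
Reactants: 25 hydroxy ester
Product: 26 methyl (2R,4E)-2-(tert-butyldimethylsilyloxy)-5,9-dimethyldeca-4,8-dienoate
Conditions: TBSCl, imidazole, DMF, 25 °C
Reagents that add atoms: tert-butyldimethylsilyl chloride, CC(C)(C)[Si](C)(C)Cl
Why: standard silyl protection of the secondary alcohol.

**Step 14**
Reactants: 26 silyloxy ester
Product: 28 (3R,5E)-3-(tert-butyldimethylsilyloxy)-6,10-dimethylundeca-5,9-dien-1-yne, via aldehyde 27 (not isolated)
Conditions: i-Bu2AlH, CH2Cl2, −78 °C; then MeOH, K2CO3, dimethyl (1-diazo-2-oxopropyl)phosphonate, −78 → 25 °C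
Reagents that add atoms: dimethyl (1-diazo-2-oxopropyl)phosphonate, COP(=O)(OC)C(=[N+]=[N-])C(C)=O
Why: one-pot partial ester reduction and Ohira–Bestmann (Seyferth–Gilbert) homologation; the α-silyloxy stereocentre is retained.

**Step 15**
Reactants: 28 alkyne
Product: 30 (1E,3R,5E)-3-(tert-butyldimethylsilyloxy)-1-iodo-2,6,10-trimethylundeca-1,5,9-triene, via alkenylalane 29 (not isolated)
Conditions: Me3Al, Cp2ZrCl2 (50 mol %), CH2Cl2, 0 → 25 °C; then I2, THF, −30 °C
Reagents that add atoms: trimethylaluminium, C[Al](C)C; iodine, II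
Why: Negishi syn-carboalumination/iodination of the propargylic silyl ether gives the E alkenyl iodide with the C10 methyl in place.

**Step 16**
Reactants: 17 (Z)-alkene acetal lactone; 30 alkenyl iodide
Product: 32 coupled seco-compound (C5–OH free, C1 chain as OTBDPS, C2=C(CH3)CH(OEt)2, full side chain with C11–OTBS), via caesium carboxylate 31 (not isolated)
Conditions: CsOH·H2O (1.05 equiv), THF/H2O, 25 °C, evaporate; then FeCl3 (10 mol %), NiBr2(MeOCH2CH2OMe) (10 mol %), 4,4′-di-tert-butyl-2,2′-bipyridine (15 mol %), 30 (1.3 equiv), MeCN/DMA, 390 nm LEDs, 25 °C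
Reagents that add atoms: none
Why: Proposed new method: one-pot lactone hydrolysis and light-driven iron/nickel decarboxylative alkenylation, in which carboxylate-to-metal charge transfer at trivalent iron gives divalent iron and an acyloxy radical that loses CO2 to the primary C8 radical, this is captured by the bipyridine-ligated alkenylnickel halide formed from 30, and reductive elimination from trivalent nickel forms the C8–C9 bond with retention of the E geometry while the nickel/iron couple closes both cycles; closest known reaction type is nickel-metallaphotoredox decarboxylative vinylation of α-heteroatom acids and iron-LMCT/nickel decarboxylative arylation of unactivated acids, not yet shown for a lactone-derived primary carboxylate with a free tertiary alcohol and a trisubstituted alkenyl iodide.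

**Step 17**
Reactants: 32 coupled seco-compound
Product: 33 triol enal (target lacking the acetyl and myristoyl groups)
Conditions: HF·pyridine, pyridine/THF, 0 → 25 °C; then H2O/THF, 25 °C
Reagents that add atoms: water, O
Why: fluoride cleavage of both silyl ethers and mild acid hydrolysis of the diethyl acetal unveil the Z-enal without touching the alkene geometries or stereocentres.

**Step 18**
Reactants: 33 triol enal
Product: 34 primary myristate (C11–OH and C5–OH free)
Conditions: tetradecanoyl chloride (1.05 equiv), 2,4,6-collidine, CH2Cl2, −78 → −40 °C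
Reagents that add atoms: tetradecanoyl chloride, CCCCCCCCCCCCCC(=O)Cl
Why: chemoselective acylation of the unhindered primary alcohol over the secondary allylic and tertiary alcohols.

**Step 19**
Reactants: 34 primary myristate
Product: 35 target
Conditions: Ac2O, pyridine, DMAP (cat.), CH2Cl2, 0 °C
Reagents that add atoms: acetic anhydride, CC(=O)OC(C)=O
Why: acetylation of the secondary allylic alcohol; the tertiary alcohol next to the quaternary carbon does not react under these conditions.

## Compound list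

1 | (1S,5R)-(−)-nopinone | CC1(C)[C@@H]2CCC(=O)[C@H]1C2 | starting material
2 | lithium enolate of 1 | CC1(C)[C@@H]2CC=C(O[Li])[C@H]1C2 | intermediate
3 | (1S,5S)-apoverbenone | CC1(C)[C@@H]2C=CC(=O)[C@H]1C2 | intermediate
4 | bromomagnesium enolate after conjugate addition | CC1(C)[C@@H]2[C@@H](CCCO[Si](c3ccccc3)(c4ccccc4)C(C)(C)C)C=C(O[Mg]Br)[C@H]1C2 | intermediate
5 | (1S,4R,5S)-4-[3-(TBDPS-oxy)propyl]-3,6,6-trimethylbicyclo[3.1.1]heptan-2-one (C3 mixture) | CC1(C)[C@@H]2[C@@H](CCCO[Si](c3ccccc3)(c4ccccc4)C(C)(C)C)C(C)C(=O)[C@H]1C2 | intermediate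
6 | ring-opened trimethylsilyl enol ether with 2-iodopropan-2-yl group | CC(C)(C)[Si](c3ccccc3)(c4ccccc4)OCCC[C@@H]1[C@@H](C(C)(C)I)CC=C(O[Si](C)(C)C)C1C | intermediate
7 | (3R,4S)-3-[3-(TBDPS-oxy)propyl]-2-methyl-4-isopropenylcyclohexanone (C2 mixture) | CC(C)(C)[Si](c3ccccc3)(c4ccccc4)OCCC[C@@H]1[C@@H](C(C)=C)CCC(=O)C1C | intermediate
8 | Michael adduct, methyl propanoate on quaternary C6 | CC(C)(C)[Si](c3ccccc3)(c4ccccc4)OCCC[C@@H]1[C@@H](C(C)=C)CCC(=O)[C@@]1(C)CCC(=O)OC | intermediate
9 | tertiary hydroxy ester | CC(C)(C)[Si](c3ccccc3)(c4ccccc4)OCCC[C@@H]1[C@@H](C(C)=C)CC[C@](C)(O)[C@@]1(C)CCC(=O)OC | intermediate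
10 | trans-fused δ-lactone with isopropenyl | CC(C)(C)[Si](c3ccccc3)(c4ccccc4)OCCC[C@@H]1[C@@H](C(C)=C)CC[C@](C)(O2)[C@@]1(C)CCC2=O | intermediate
11 | α-methoxy hydroperoxide | CC(C)(C)[Si](c3ccccc3)(c4ccccc4)OCCC[C@@H]1[C@@H](C(C)(OC)OO)CC[C@](C)(O2)[C@@]1(C)CCC2=O | intermediate
12 | TEMPO alkoxyamine at C2 (C2 mixture) | CC(C)(C)[Si](c3ccccc3)(c4ccccc4)OCCC[C@@H]1C(ON5C(C)(C)CCCC5(C)C)CC[C@](C)(O2)[C@@]1(C)CCC2=O | intermediate
13 | ketolactone (C2 ketone) | CC(C)(C)[Si](c3ccccc3)(c4ccccc4)OCCC[C@@H]1C(=O)CC[C@](C)(O2)[C@@]1(C)CCC2=O | intermediate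
14 | potassium enolate (C2=C3) | CC(C)(C)[Si](c3ccccc3)(c4ccccc4)OCCC[C@@H]1C(O[K])=CC[C@](C)(O2)[C@@]1(C)CCC2=O | intermediate
15 | enol triflate | CC(C)(C)[Si](c3ccccc3)(c4ccccc4)OCCC[C@@H]1C(OS(=O)(=O)C(F)(F)F)=CC[C@](C)(O2)[C@@]1(C)CCC2=O | intermediate
16 | diene acetal | CC(C)(C)[Si](c3ccccc3)(c4ccccc4)OCCC[C@@H]1C(C(=C)C(OCC)OCC)=CC[C@](C)(O2)[C@@]1(C)CCC2=O | intermediate
17 | (Z)-alkene acetal lactone | CC(C)(C)[Si](c3ccccc3)(c4ccccc4)OCCC[C@@H]1/C(=C(/C)C(OCC)OCC)CC[C@](C)(O2)[C@@]1(C)CCC2=O | intermediate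
18 | 6-methylhept-5-en-2-one | CC(=O)CCC=C(C)C | starting material
19 | diethyl 6-methylhepta-1,5-dien-2-yl phosphate | CCOP(=O)(OCC)OC(=C)CCC=C(C)C | intermediate
20 | 6-methylhept-5-en-1-yne | C#CCCC=C(C)C | intermediate
21 | (E)-alkenyl(dimethyl)alane | C[Al](C)/C=C(\C)CCC=C(C)C | intermediate
22 | (E)-1-iodo-2,6-dimethylhepta-1,5-diene | I/C=C(\C)CCC=C(C)C | intermediate
23 | methyl (R)-glycidate | COC(=O)[C@H]1CO1 | starting material
24 | (E)-alkenylmagnesium bromide | Br[Mg]/C=C(\C)CCC=C(C)C | intermediate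
25 | methyl (2R,4E)-2-hydroxy-5,9-dimethyldeca-4,8-dienoate | COC(=O)[C@H](O)C/C=C(\C)CCC=C(C)C | intermediate
26 | TBS ether of 25 | COC(=O)[C@H](O[Si](C)(C)C(C)(C)C)C/C=C(\C)CCC=C(C)C | intermediate
27 | (2R,4E)-2-(TBS-oxy)-5,9-dimethyldeca-4,8-dienal | O=C[C@H](O[Si](C)(C)C(C)(C)C)C/C=C(\C)CCC=C(C)C | intermediate
28 | (3R,5E)-3-(TBS-oxy)-6,10-dimethylundeca-5,9-dien-1-yne | C#C[C@@H](C/C=C(\C)CCC=C(C)C)O[Si](C)(C)C(C)(C)C | intermediate
29 | alkenyl(dimethyl)alane from 28 | C[Al](C)/C=C(\C)[C@@H](C/C=C(\C)CCC=C(C)C)O[Si](C)(C)C(C)(C)C | intermediate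
30 | (1E,3R,5E)-3-(TBS-oxy)-1-iodo-2,6,10-trimethylundeca-1,5,9-triene | I/C=C(\C)[C@@H](C/C=C(\C)CCC=C(C)C)O[Si](C)(C)C(C)(C)C | intermediate
31 | caesium seco-carboxylate | CC(C)(C)[Si](c3ccccc3)(c4ccccc4)OCCC[C@@H]1/C(=C(/C)C(OCC)OCC)CC[C@](C)(O)[C@@]1(C)CCC(=O)[O-].[Cs+] | intermediate
32 | coupled bis-silyl ether acetal | CC(C)(C)[Si](c3ccccc3)(c4ccccc4)OCCC[C@@H]1/C(=C(/C)C(OCC)OCC)CC[C@](C)(O)[C@@]1(C)CC/C=C(\C)[C@@H](C/C=C(\C)CCC=C(C)C)O[Si](C)(C)C(C)(C)C | intermediate
33 | triol enal | OCCC[C@@H]1/C(=C(/C)C=O)CC[C@](C)(O)[C@@]1(C)CC/C=C(\C)[C@@H](C/C=C(\C)CCC=C(C)C)O | intermediate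
34 | primary myristate | CCCCCCCCCCCCCC(=O)OCCC[C@@H]1/C(=C(/C)C=O)CC[C@](C)(O)[C@@]1(C)CC/C=C(\C)[C@@H](C/C=C(\C)CCC=C(C)C)O | intermediate
35 | CNP0184857.1 | CCCCCCCCCCCCCC(=O)OCCC[C@@H]1/C(=C(/C)C=O)CC[C@](C)(O)[C@@]1(C)CC/C=C(\C)[C@@H](C/C=C(\C)CCC=C(C)C)OC(C)=O | target

## Step count and risks

Total steps: 19. Longest linear sequence: 13 (steps 1–9, then 16–19).

**Step 16 (new photochemical coupling).** It is untested; the free tertiary alkoxide could undergo competing β-scission, and the C8 radical could cyclise onto the tetrasubstituted alkene. Fallback with known chemistry, setting out from 17: LiOH opens the lactone, and in the same flask Et3SiOTf/2,6-lutidine followed by K2CO3/MeOH gives the triethylsilyl-protected seco-acid F1. N-Hydroxytetrachlorophthalimide and N,N′-diisopropylcarbodiimide give the redox-active ester F2. Nickel-electrocatalytic decarboxylative alkenylation with 30 (NiCl2·6H2O, 2,2′-bipyridine, AgNO3, Mg anode, reticulated vitreous carbon cathode, DMF) gives the triethylsilyl ether of the coupled product F3. The step 17 conditions remove all silyl groups and the acetal, and the route is rejoined at 33.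

**Step 9 (1,4-hydrogenation).** The hindered 2,3-disubstituted diene may not reach the s-cis η4 geometry on chromium. Fallback, setting out from 13: isopropenylmagnesium bromide with CeCl3 at −78 °C gives the tertiary allylic alcohol F4. Pyridinium chlorochromate, C5H5NH[CrO3Cl], effects oxidative 1,3-transposition (Babler–Dauben) to the enal. This fallback is not geometry-locked: the Z-enal lactone F5 must be separated from its E isomer by chromatography, and the E isomer is recycled with catalytic I2. HC(OEt)3 and pyridinium p-toluenesulfonate in EtOH convert F5 into 17.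

**Step 4 (Michael addition).** Regio- and diastereoselectivity at the hindered enolate and bis-addition are the concerns. Fallback, setting out from 7: KH then allyl chloroformate trap the more substituted enolate as the allyl enol carbonate F6. Pd2(dba)3 (dba = dibenzylideneacetone) with PPh3 gives, by Tsuji decarboxylative allylation, the α-allyl-α-methyl ketone F7 with allyl trans to the C1 chain. MeMgBr/CeCl3 gives the tertiary alcohol F8. 9-Borabicyclo[3.3.1]nonane then NaBO3·4H2O hydroborates only the monosubstituted alkene to the diol F9. TEMPO/PhI(OAc)2 oxidises F9 through the lactol to the lactone 10.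

## Further compounds

F1 | step 16 | triethylsilyl-protected seco-acid | CC(C)(C)[Si](c3ccccc3)(c4ccccc4)OCCC[C@@H]1/C(=C(/C)C(OCC)OCC)CC[C@](C)(O[Si](CC)(CC)CC)[C@@]1(C)CCC(O)=O
F2 | step 16 | N-(acyloxy)tetrachlorophthalimide redox-active ester | CC(C)(C)[Si](c3ccccc3)(c4ccccc4)OCCC[C@@H]1/C(=C(/C)C(OCC)OCC)CC[C@](C)(O[Si](CC)(CC)CC)[C@@]1(C)CCC(=O)ON5C(=O)c6c(Cl)c(Cl)c(Cl)c(Cl)c6C5=O
F3 | step 16 | triethylsilyl ether of the coupled product | CC(C)(C)[Si](c3ccccc3)(c4ccccc4)OCCC[C@@H]1/C(=C(/C)C(OCC)OCC)CC[C@](C)(O[Si](CC)(CC)CC)[C@@]1(C)CC/C=C(\C)[C@@H](C/C=C(\C)CCC=C(C)C)O[Si](C)(C)C(C)(C)C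
F4 | step 9 | tertiary allylic alcohol (C2 mixture) | CC(C)(C)[Si](c3ccccc3)(c4ccccc4)OCCC[C@@H]1C(O)(C(C)=C)CC[C@](C)(O2)[C@@]1(C)CCC2=O
F5 | step 9 | Z-enal lactone | CC(C)(C)[Si](c3ccccc3)(c4ccccc4)OCCC[C@@H]1/C(=C(/C)C=O)CC[C@](C)(O2)[C@@]1(C)CCC2=O
F6 | step 4 | allyl enol carbonate | CC(C)(C)[Si](c3ccccc3)(c4ccccc4)OCCC[C@@H]1[C@@H](C(C)=C)CCC(OC(=O)OCC=C)=C1C
F7 | step 4 | α-allyl-α-methyl ketone | CC(C)(C)[Si](c3ccccc3)(c4ccccc4)OCCC[C@@H]1[C@@H](C(C)=C)CCC(=O)[C@@]1(C)CC=C
F8 | step 4 | tertiary alcohol with allyl group | CC(C)(C)[Si](c3ccccc3)(c4ccccc4)OCCC[C@@H]1[C@@H](C(C)=C)CC[C@](C)(O)[C@@]1(C)CC=C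
F9 | step 4 | primary/tertiary diol | CC(C)(C)[Si](c3ccccc3)(c4ccccc4)OCCC[C@@H]1[C@@H](C(C)=C)CC[C@](C)(O)[C@@]1(C)CCCO
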